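**Retrosynthetic overview**
1. Xestin A ⇒ its free carboxylic acid, by Fischer esterification in acidic methanol, which also equilibrates the peroxyketal carbon. Ring numbering used throughout: O1, O2, C3 (the CH bearing CH2CO2Me), C4=C5, C6 (the peroxyketal carbon).
2. Key disconnection: both C–O bonds of the O1–O2 bridge. H2O2 is stitched between C6 and C3 of a Z-alkenyl β-lactone, first by ketal perhydrolysis at C6 and then by 6-exo-tet SN2 opening of the lactone at C3 with inversion.
3. Enabling feature: C3 carries O2 and stands β to the ester carbonyl (O2–C3–CH2–C=O). This C–O bond and the carboxyl group therefore fold back into a β-lactone whose own carboxylate is the leaving group. C6 lies 1,4 to C3 across the cis C4=C5 bond, so a hydroperoxide on C6 reaches C3 through a six-membered transition state.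
4. Z-alkenyl β-lactone ⇒ alkynyl β-lactone (Lindlar) ⇒ ketal-protected ynal + ketene (catalytic asymmetric [2+2], the only controlling stereocentre) ⇒ dienyl Grignard reagent + Weinreb ynamide. The side chain comes from sorbyl acetate + 12-bromododecan-1-ol.
5. Ring order: the temporary β-lactone ring forms first (step 7). The 1,2-dioxine ring is the last and only skeletal ring (step 9), and the β-lactone is consumed in the same event.

Key step: step 9

Assumption: the enantiomer of the valine-derived triamine ligand used in step 7 is the one that delivers the S-configured lactone; the sense of induction is to be confirmed on a model ynal.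

**Step 1**
Reactants: 1 12-bromododecan-1-ol; 2 (2E,4E)-hexa-2,4-dien-1-yl acetate (sorbyl acetate)
Product: 5 (14E,16E)-octadeca-14,16-dien-1-ol, via chloromagnesium bromododecanolate 3 (not isolated), via alkoxide Grignard reagent 4 (not isolated)
Conditions: MeMgCl (1.0 equiv), THF, 0 °C; Mg turnings, THF, 45 °C; then 2, Li2CuCl4 (3 mol %), THF, −10 °C to rt; aq NH4Cl
Reagents that add atoms: none
Why: The magnesium alkoxide masks the hydroxyl so that the Grignard reagent can form, and the copper-catalysed (Kochi-type) coupling of alkyl Grignard reagents with sorbyl acetate takes place at the acetate-bearing carbon with retention of the E,E-diene, as used for dienol pheromones.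

**Step 2**
Reactants: 5 (14E,16E)-octadeca-14,16-dien-1-ol
Product: 6 (2E,4E)-18-bromooctadeca-2,4-diene
Conditions: CBr4, PPh3, CH2Cl2, 0 °C
Reagents that add atoms: carbon tetrabromide, BrC(Br)(Br)Br
Why: The Appel reaction converts a primary alcohol into the bromide under neutral conditions that leave the remote diene untouched.

**Step 3**
Reactants: 7 tert-butyldimethyl(prop-2-yn-1-yloxy)silane; 8 N-methoxy-N-methylcarbamoyl chloride
Product: 10 4-[(tert-butyldimethylsilyl)oxy]-N-methoxy-N-methylbut-2-ynamide, via lithium acetylide 9 (not isolated)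
Conditions: n-BuLi, THF, −78 °C; then 8, −78 to 0 °C
Reagents that add atoms: none
Why: Acylation of a lithium acetylide with the carbamoyl chloride gives the Weinreb ynamide directly, and the chelating amide does not react a second time.

**Step 4**
Reactants: 6 (2E,4E)-18-bromooctadeca-2,4-diene; 10 4-[(tert-butyldimethylsilyl)oxy]-N-methoxy-N-methylbut-2-ynamide
Product: 13 (18E,20E)-1-[(tert-butyldimethylsilyl)oxy]docosa-18,20-dien-2-yn-4-one, via octadecadienylmagnesium bromide 11 (not isolated), via tetrahedral magnesium adduct 12 (not isolated)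
Conditions: 6, Mg turnings, THF, 40 °C; then 10, THF, −78 to −20 °C; poured into cold aq NaHSO4
Reagents that add atoms: none
Why: In the Weinreb ketone synthesis the chelated tetrahedral adduct survives until the quench, so a single 1,2-addition gives the ynone, and the cold acidic quench keeps the released hydroxylamine from adding to it.

**Step 5**
Reactants: 13 (18E,20E)-1-[(tert-butyldimethylsilyl)oxy]docosa-18,20-dien-2-yn-4-one
Product: 14 (18E,20E)-4,4-dimethoxydocosa-18,20-dien-2-yn-1-ol
Conditions: HC(OMe)3, MeOH, camphorsulfonic acid (5 mol %), rt; Et3N quench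
Reagents that add atoms: trimethyl orthoformate, COC(OC)OC
Why: Acid-catalysed ketalisation with orthoformate as water scavenger is established for alkynyl ketones, and the same medium methanolyses the primary silyl ether, so the ketone is masked and the alcohol freed in one operation.

**Step 6**
Reactants: 14 (18E,20E)-4,4-dimethoxydocosa-18,20-dien-2-yn-1-ol
Product: 15 (18E,20E)-4,4-dimethoxydocosa-18,20-dien-2-ynal
Conditions: MnO2 (activated, excess), CH2Cl2, rt
Reagents that add atoms: none
Why: MnO2 oxidation is selective for propargylic alcohols and is neutral, so the acid-labile ketal and the diene are preserved.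

**Step 7**
Reactants: 15 (18E,20E)-4,4-dimethoxydocosa-18,20-dien-2-ynal; 16 acetyl bromide
Product: 18 (4S)-4-[(17E,19E)-3,3-dimethoxyhenicosa-17,19-dien-1-yn-1-yl]oxetan-2-one, via ketene 17 (not isolated)
Conditions: 16 (slow addition), i-Pr2NEt, MeAl[(CF3SO2NCH(i-Pr)CH2)2NBn] (10 mol %), CH2Cl2, −50 °C
Reagents that add atoms: none
Why: In the catalytic asymmetric acyl halide–aldehyde cyclocondensation (ketene–aldehyde [2+2] cycloaddition), for which electron-poor ynals are among the best substrates, the chiral aluminium Lewis acid binds the aldehyde and exposes one face to ketene, which sets the S centre.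

**Step 8**
Reactants: 18 (4S)-4-[(17E,19E)-3,3-dimethoxyhenicosa-17,19-dien-1-yn-1-yl]oxetan-2-one
Product: 19 (4S)-4-[(1Z,17E,19E)-3,3-dimethoxyhenicosa-1,17,19-trien-1-yl]oxetan-2-one
Conditions: H2 (1 atm), Pd/CaCO3 poisoned with Pb(OAc)2 (Lindlar catalyst), quinoline, EtOAc, 0 °C, stopped after 1 equiv H2; filtered through Celite, used crude
Reagents that add atoms: none
Why: In the Lindlar semihydrogenation, syn addition of one equivalent of H2 to the strongly adsorbing alkyne gives the Z-alkene, while the internal E,E-diene, the ketal and the β-lactone bind the poisoned catalyst far less well and should stay untouched.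

**Step 9**
Reactants: 19 (4S)-4-[(1Z,17E,19E)-3,3-dimethoxyhenicosa-1,17,19-trien-1-yl]oxetan-2-one
Product: 21 2-[(3R,6R)-6-methoxy-6-[(14E,16E)-octadeca-14,16-dien-1-yl]-3,6-dihydro-1,2-dioxin-3-yl]acetic acid, via hydroperoxy ketal lactone 20 (not isolated)
Conditions: H2O2 (anhydrous, 3 equiv, Et2O solution), camphorsulfonic acid (10 mol %), CH2Cl2, −20 to 0 °C
Reagents that add atoms: hydrogen peroxide, OO
Why: Proposed new method: acid-catalysed exchange of one methoxy group of the allylic ketal for H2O2 (known ketal perhydrolysis) gives hydroperoxy ketal 20, whose terminal peroxide oxygen attacks the alkyl carbon of the β-lactone from the back and expels the carboxylate, so that H2O2 is stitched between C6 and C3 and the acid is released in the same event. The closest known reaction types are the alkyl–oxygen (BAL2) opening of β-lactones by neutral oxygen nucleophiles, azide or thiolates with inversion, the perhydrolysis of β-lactones to β-hydroperoxy acids, and the 6-exo-tet cyclisation of hydroperoxy ketals onto epoxides, oxetanes and sulfonates, and their union on a β-lactone has not been described. The 1,2-dioxine ring closes in the 6-exo-tet mode (O2–C3 bond), with the cis C4=C5 bond holding the two termini together and the breaking C–O bond aligned with the alkene π system in a half-chair transition state. C3 is set stereospecifically by inversion of the lactone centre (S to R), and C6 is set under reversible ketal exchange by the anomeric preference for a pseudoaxial methoxy group with both carbon chains pseudoequatorial, which is the 3,6-cis R,R isomer. The step needs alkyl–oxygen and not acyl–oxygen cleavage, which the tether secures because attack at the carbonyl would need an eight-membered ring; it needs SN2 and not ionisation, which the electron-withdrawing ketal next to the allyl system and the low temperature favour; and it needs six-ring and not five-ring closure, which is why the ketone is carried as its dimethyl ketal, without a carbonyl or hemiketal oxygen. The remote diene is inert to H2O2 in the absence of a peracid or a metal catalyst, which is the reason for using a non-photochemical peroxide source.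

**Step 10**
Reactants: 21 2-[(3R,6R)-6-methoxy-6-[(14E,16E)-octadeca-14,16-dien-1-yl]-3,6-dihydro-1,2-dioxin-3-yl]acetic acid
Product: 22 xestin A, methyl 2-[(3R,6R)-6-methoxy-6-[(14E,16E)-octadeca-14,16-dien-1-yl]-3,6-dihydro-1,2-dioxin-3-yl]acetate
Conditions: MeOH, camphorsulfonic acid (10 mol %), rt; solid NaHCO3 quench
Reagents that add atoms: methanol, CO
Why: In this Fischer esterification the unhindered acid is esterified while the same acid reversibly ionises the C6–OMe bond to a ring peroxycarbenium ion, so C6 should settle under thermodynamic (anomeric) control in the 3,6-cis R,R form, any over-exchange at C6 from step 9 is reversed by mass action of methanol, and C3 has no pathway for epimerisation under acid.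

**Compound list**
1 | 12-bromododecan-1-ol | OCCCCCCCCCCCCBr | starting material
2 | (2E,4E)-hexa-2,4-dien-1-yl acetate (sorbyl acetate) | C/C=C/C=C/COC(C)=O | starting material
3 | chloromagnesium 12-bromododecan-1-olate | Cl[Mg]OCCCCCCCCCCCCBr | intermediate
4 | 12-(chloromagnesiooxy)dodecylmagnesium bromide | Cl[Mg]OCCCCCCCCCCCC[Mg]Br | intermediate
5 | (14E,16E)-octadeca-14,16-dien-1-ol | C/C=C/C=C/CCCCCCCCCCCCCO | intermediate
6 | (2E,4E)-18-bromooctadeca-2,4-diene | C/C=C/C=C/CCCCCCCCCCCCCBr | intermediate
7 | tert-butyldimethyl(prop-2-yn-1-yloxy)silane | C#CCO[Si](C)(C)C(C)(C)C | starting material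
8 | N-methoxy-N-methylcarbamoyl chloride | CON(C)C(=O)Cl | starting material
9 | lithium 3-[(tert-butyldimethylsilyl)oxy]prop-1-yn-1-ide | [Li]C#CCO[Si](C)(C)C(C)(C)C | intermediate
10 | 4-[(tert-butyldimethylsilyl)oxy]-N-methoxy-N-methylbut-2-ynamide | CON(C)C(=O)C#CCO[Si](C)(C)C(C)(C)C | intermediate
11 | (14E,16E)-octadeca-14,16-dien-1-ylmagnesium bromide | C/C=C/C=C/CCCCCCCCCCCCC[Mg]Br | intermediate
12 | tetrahedral bromomagnesium adduct of 11 and 10 | C/C=C/C=C/CCCCCCCCCCCCCC(O[Mg]Br)(N(C)OC)C#CCO[Si](C)(C)C(C)(C)C | intermediate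
13 | (18E,20E)-1-[(tert-butyldimethylsilyl)oxy]docosa-18,20-dien-2-yn-4-one | C/C=C/C=C/CCCCCCCCCCCCCC(=O)C#CCO[Si](C)(C)C(C)(C)C | intermediate
14 | (18E,20E)-4,4-dimethoxydocosa-18,20-dien-2-yn-1-ol | C/C=C/C=C/CCCCCCCCCCCCCC(OC)(OC)C#CCO | intermediate
15 | (18E,20E)-4,4-dimethoxydocosa-18,20-dien-2-ynal | C/C=C/C=C/CCCCCCCCCCCCCC(OC)(OC)C#CC=O | intermediate
16 | acetyl bromide | CC(=O)Br | starting material
17 | ketene | C=C=O | intermediate
18 | (4S)-4-[(17E,19E)-3,3-dimethoxyhenicosa-17,19-dien-1-yn-1-yl]oxetan-2-one | C/C=C/C=C/CCCCCCCCCCCCCC(OC)(OC)C#C[C@@H]1CC(=O)O1 | intermediate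
19 | (4S)-4-[(1Z,17E,19E)-3,3-dimethoxyhenicosa-1,17,19-trien-1-yl]oxetan-2-one | C/C=C/C=C/CCCCCCCCCCCCCC(OC)(OC)/C=C\[C@@H]1CC(=O)O1 | intermediate
20 | (4S)-4-[(1Z,17E,19E)-3-hydroperoxy-3-methoxyhenicosa-1,17,19-trien-1-yl]oxetan-2-one (both epimers at the ketal carbon, interconverting) | C/C=C/C=C/CCCCCCCCCCCCCC(OC)(OO)/C=C\[C@@H]1CC(=O)O1 | intermediate
21 | 2-[(3R,6R)-6-methoxy-6-[(14E,16E)-octadeca-14,16-dien-1-yl]-3,6-dihydro-1,2-dioxin-3-yl]acetic acid | C/C=C/C=C/CCCCCCCCCCCCC[C@]1(OC)C=C[C@@H](CC(=O)O)OO1 | intermediate
22 | xestin A, methyl 2-[(3R,6R)-6-methoxy-6-[(14E,16E)-octadeca-14,16-dien-1-yl]-3,6-dihydro-1,2-dioxin-3-yl]acetate | C/C=C/C=C/CCCCCCCCCCCCC[C@]1(OC)C=C[C@@H](CC(=O)OC)OO1 | target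

**Step count**
Total step count: 10.
Longest linear sequence: 9 steps (1, 2, 4, 5, 6, 7, 8, 9, 10) from 12-bromododecan-1-ol.

**Steps most likely to fail**

**1. Step 9 (bears the label "Proposed new method:").**
What may go wrong:
- competing acyl–oxygen perhydrolysis or methanolysis of the lactone;
- ionisation at the allylic carbon with erosion of the stereochemical integrity;
- hydrolysis of the ketal followed by five-ring closure and aromatisation;
- Z to E isomerisation at the oxocarbenium stage.

The fallback uses known chemistry. It sets out from 15 and comes back at 22. Wittig olefination of 15 with methyl (triphenylphosphoranylidene)acetate (CH2Cl2, rt) gives methyl (2E,20E,22E)-6,6-dimethoxytetracosa-2,20,22-trien-4-ynoate F1. Lindlar semihydrogenation gives methyl (2E,4Z,20E,22E)-6,6-dimethoxytetracosa-2,4,20,22-tetraenoate F2. Ketal perhydrolysis (H2O2 in Et2O, camphorsulfonic acid cat.) gives racemic methyl (2E,4Z,20E,22E)-6-hydroperoxy-6-methoxytetracosa-2,4,20,22-tetraenoate F3. Amine-catalysed intramolecular peroxy-Michael addition (Et2NH cat., CF3CH2OH) is the established entry to 3-alkoxy-1,2-dioxane-6-acetates. Followed by equilibration in acidic methanol it gives racemic material. From this, 22 is separated from its enantiomer, ent-xestin A F4, by preparative HPLC on a chiral stationary phase.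

**2. Step 7.**
What may go wrong: attack of acetyl bromide or of the Lewis acid on the ketal, and insufficient facial discrimination at the aldehyde.

The fallback sets out from 15 and comes back at 18. It replaces the cycloaddition by an aldol/lactonisation sequence. Mukaiyama aldol addition of 1-(tert-butylthio)-1-(trimethylsilyloxy)ethene is run under Ti(OiPr)4/BINOL catalysis, with the BINOL enantiomer chosen for the S carbinol. It gives S-tert-butyl (3S,20E,22E)-6,6-dimethoxy-3-[(trimethylsilyl)oxy]tetracosa-20,22-dien-4-ynethioate F5. Buffered fluoride (Bu4NF/AcOH) gives S-tert-butyl (3S,20E,22E)-3-hydroxy-6,6-dimethoxytetracosa-20,22-dien-4-ynethioate F6. LiOH in aqueous THF gives (3S,20E,22E)-3-hydroxy-6,6-dimethoxytetracosa-20,22-dien-4-ynoic acid F7. Carboxyl activation with PhSO2Cl in pyridine at 0 °C closes the β-lactone with retention at the carbinol carbon.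

**3. Step 8.**
What may go wrong: over-reduction of the new alkene, partial saturation or isomerisation of the remote diene, and hydrogenolysis of the propargylic C–O bond of the strained lactone.

The fallback sets out from 6 and comes back at 19. It takes the Z-alkene from a furan ring instead of from an alkyne. Bromide 6 alkylates 2-furyllithium F8 (furan, n-BuLi, THF) to give 2-[(14E,16E)-octadeca-14,16-dien-1-yl]furan F9. Dye-sensitised photooxygenation follows (O2, tetraphenylporphyrin, visible light, CH2Cl2, −78 °C), and the furan should react far faster with singlet oxygen than an acyclic dialkyl diene. This gives 1-[(14E,16E)-octadeca-14,16-dien-1-yl]-2,3,7-trioxabicyclo[2.2.1]hept-5-ene F10. Reduction in the same flask with Me2S gives (2Z,18E,20E)-4-oxodocosa-2,18,20-trienal F11. Cyclocondensation with 16 under the conditions of step 7 gives (4S)-4-[(1Z,17E,19E)-3-oxohenicosa-1,17,19-trien-1-yl]oxetan-2-one F12. Aprotic ketalisation (MeOSiMe3, Me3SiOTf cat., CH2Cl2, −78 °C) then gives 19.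

**Further compounds**
F1 | step 9 | methyl (2E,20E,22E)-6,6-dimethoxytetracosa-2,20,22-trien-4-ynoate | C/C=C/C=C/CCCCCCCCCCCCCC(OC)(OC)C#C/C=C/C(=O)OC
F2 | step 9 | methyl (2E,4Z,20E,22E)-6,6-dimethoxytetracosa-2,4,20,22-tetraenoate | C/C=C/C=C/CCCCCCCCCCCCCC(OC)(OC)/C=C\C=C\C(=O)OC
F3 | step 9 | methyl (2E,4Z,20E,22E)-6-hydroperoxy-6-methoxytetracosa-2,4,20,22-tetraenoate (racemic) | C/C=C/C=C/CCCCCCCCCCCCCC(OC)(OO)/C=C\C=C\C(=O)OC
F4 | step 9 | ent-xestin A, methyl 2-[(3S,6S)-6-methoxy-6-[(14E,16E)-octadeca-14,16-dien-1-yl]-3,6-dihydro-1,2-dioxin-3-yl]acetate | C/C=C/C=C/CCCCCCCCCCCCC[C@@]1(OC)C=C[C@H](CC(=O)OC)OO1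
F5 | step 7 | S-tert-butyl (3S,20E,22E)-6,6-dimethoxy-3-[(trimethylsilyl)oxy]tetracosa-20,22-dien-4-ynethioate | C/C=C/C=C/CCCCCCCCCCCCCC(OC)(OC)C#C[C@@H](O[Si](C)(C)C)CC(=O)SC(C)(C)C
F6 | step 7 | S-tert-butyl (3S,20E,22E)-3-hydroxy-6,6-dimethoxytetracosa-20,22-dien-4-ynethioate | C/C=C/C=C/CCCCCCCCCCCCCC(OC)(OC)C#C[C@@H](O)CC(=O)SC(C)(C)C
F7 | step 7 | (3S,20E,22E)-3-hydroxy-6,6-dimethoxytetracosa-20,22-dien-4-ynoic acid | C/C=C/C=C/CCCCCCCCCCCCCC(OC)(OC)C#C[C@@H](O)CC(=O)O
F8 | step 8 | 2-furyllithium | [Li]c1ccco1
F9 | step 8 | 2-[(14E,16E)-octadeca-14,16-dien-1-yl]furan | C/C=C/C=C/CCCCCCCCCCCCCc1ccco1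
F10 | step 8 | 1-[(14E,16E)-octadeca-14,16-dien-1-yl]-2,3,7-trioxabicyclo[2.2.1]hept-5-ene (racemic) | C/C=C/C=C/CCCCCCCCCCCCCC12C=CC(OO1)O2
F11 | step 8 | (2Z,18E,20E)-4-oxodocosa-2,18,20-trienal | C/C=C/C=C/CCCCCCCCCCCCCC(=O)/C=C\C=O
F12 | step 8 | (4S)-4-[(1Z,17E,19E)-3-oxohenicosa-1,17,19-trien-1-yl]oxetan-2-one | C/C=C/C=C/CCCCCCCCCCCCCC(=O)/C=C\[C@@H]1CC(=O)O1
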